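Atom numbers are labdane numbers: C4 carries the ester, C8 the methylidene carbon C17, C9 the side chain, C10 the angular methyl.

**Plan**
- Retrosynthesis: cut the palmitate C15–O bond, then C13=C14 (olefination of a C13 methyl ketone), return a ketone to C3 and cut C4–CH3, then cut C4–C5 and C9–C10 together to an acyclic (E,E)-dienyl β-keto ester, and cut that at C1–C2 into an acetoacetate dianion and an allylic bromide from (E)-geranylacetone.
- Enabling feature: C4 bears the ester and C3 can bear a temporary ketone, so C4 can become a 1,3-dicarbonyl radical. C5=C10 and C8=C9 then sit in 1,5-relation, so ring A (C4–C5) and then ring B (C10–C9) zip up, and C8 carries the C17 methyl that loses hydrogen to give the exocyclic alkene.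
- Forward order: the chain is built linearly (steps 1–5); rings A and B form in one oxidative radical cascade, ring B last (step 6); then ester exchange, C4 methylation, C14–C15 by olefination, C3 deoxygenation, reduction at C15 and acylation.
- Stereochemistry: the trans ring fusion and C9 follow from chair–chair cyclisation of the E,E-diene; the absolute sense comes from a (+)-8-phenylmenthyl ester that is later exchanged for methyl; C4 is set by α-face methylation anti to the 10-methyl; 13E comes from the olefination.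

Key step: step 6

Assumption: (E)-geranylacetone is used as the isomerically pure 5E compound (freed from the 5Z isomer before use if necessary).
Assumption: the facial sense of the (+)-(1S,2R,5S)-8-phenylmenthyl ester is taken from the π-stacking model for the metal-chelated radical of this substrate class; should it prove opposite, the commercially available (−)-enantiomer is used in the same sequence.

Step 1
Reactants: 1 (E)-geranylacetone
Product: 2 2-[(3E)-4,8-dimethylnona-3,7-dien-1-yl]-2-methyl-1,3-dioxolane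
Conditions: HOCH2CH2OH, PPTS (cat.), benzene, reflux, Dean–Stark
Reagents that add atoms: ethylene glycol OCCO
Why: Acid-catalysed ketalisation with azeotropic removal of water masks the future C13 ketone so that it survives the strongly basic dianion alkylation of step 5; no stereocentre is formed.

Step 2
Reactants: 2 2-[(3E)-4,8-dimethylnona-3,7-dien-1-yl]-2-methyl-1,3-dioxolane
Product: 3 (2E,6E)-2,6-dimethyl-9-(2-methyl-1,3-dioxolan-2-yl)nona-2,6-dien-1-ol
Conditions: SeO2 (cat.), t-BuOOH, CH2Cl2, 0 °C to rt, stopped at partial conversion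
Reagents that add atoms: selenium dioxide O=[Se]=O (oxygen carrier), tert-butyl hydroperoxide CC(C)(C)OO
Why: Riley-type allylic oxidation (ene reaction then [2,3]-sigmatropic shift) should oxidise the E-methyl group of the terminal, most accessible trisubstituted alkene and give the E allylic alcohol, which fixes the later C1–C10=C5 geometry.

Step 3
Reactants: 3 (2E,6E)-2,6-dimethyl-9-(2-methyl-1,3-dioxolan-2-yl)nona-2,6-dien-1-ol
Product: 5 2-[(3E,7E)-9-bromo-4,8-dimethylnona-3,7-dien-1-yl]-2-methyl-1,3-dioxolane, via allylic mesylate 4 (not isolated)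
Conditions: MsCl, Et3N, THF, −40 °C; then LiBr, THF, 0 °C
Reagents that add atoms: methanesulfonyl chloride CS(=O)(=O)Cl (its atoms stay only in 4), lithium bromide [Li+].[Br-]
Why: Mesylation followed by SN2 displacement with bromide should give the primary allylic bromide without allylic transposition or loss of E geometry, under conditions that are not acidic for the dioxolane.

Step 4
Reactants: 6 (+)-8-phenylmenthol, 7 2,2,6-trimethyl-4H-1,3-dioxin-4-one
Product: 9 (1S,2R,5S)-5-methyl-2-(2-phenylpropan-2-yl)cyclohexyl 3-oxobutanoate, via acetylketene 8 (not isolated)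
Conditions: xylene, 140 °C, acetone distilled off
Reagents that add atoms: none
Why: Thermal retro-[4+2] cleavage of the dioxinone releases acetylketene, which the hindered secondary alcohol traps (acetoacetylation); the auxiliary stereocentres are untouched.

Step 5
Reactants: 9 (1S,2R,5S)-5-methyl-2-(2-phenylpropan-2-yl)cyclohexyl 3-oxobutanoate, 5 2-[(3E,7E)-9-bromo-4,8-dimethylnona-3,7-dien-1-yl]-2-methyl-1,3-dioxolane
Product: 12 (1S,2R,5S)-5-methyl-2-(2-phenylpropan-2-yl)cyclohexyl (6E,10E)-6,10-dimethyl-3,14-dioxopentadeca-6,10-dienoate, via acetoacetate dianion 10 (not isolated), via alkylated dioxolane ester 11 (not isolated)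
Conditions: 9, NaH, THF, 0 °C; n-BuLi, 0 °C; 5, 0 °C; then 1 M HCl, THF, rt
Reagents that add atoms: water O
Why: γ-Alkylation of an acetoacetate dianion (SN2 at the allylic bromide by the more basic terminal carbanion) forms the C1–C2 bond, and dilute acid in the work-up hydrolyses the dioxolane to the C13 methyl ketone.

Step 6
Reactants: 12 (1S,2R,5S)-5-methyl-2-(2-phenylpropan-2-yl)cyclohexyl (6E,10E)-6,10-dimethyl-3,14-dioxopentadeca-6,10-dienoate
Product: 13 (1S,2R,5S)-5-methyl-2-(2-phenylpropan-2-yl)cyclohexyl (1S,4aS,5S,8aS)-4a-methyl-6-methylidene-2-oxo-5-(3-oxobutyl)decahydronaphthalene-1-carboxylate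
Conditions: Mn(OAc)3·2H2O (2.2 equiv), Cu(OAc)2·H2O (1 equiv), Yb(OTf)3 (1 equiv), CF3CH2OH, degassed, −5 to 0 °C
Reagents that add atoms: none
Why: Mn(III) oxidises the Yb(III)-chelated enol of the β-keto ester to the C4 1,3-dicarbonyl radical, which adds 6-endo-trig to C5 of the C5=C10 alkene (ring A); the tertiary C10 radical then adds 6-endo-trig to C9 of the C8=C9 alkene (ring B, closed last), and Cu(II) captures the tertiary C8 radical and eliminates a C17 hydrogen by β-hydride elimination to give the exocyclic C8=C17 alkene, Cu(I) being reoxidised by Mn(III). The closest known reaction type is the Mn(OAc)3/Cu(OAc)2 oxidative free-radical polyene cyclisation of unsaturated β-keto esters in its lanthanide-triflate-promoted 8-phenylmenthyl ester form. Both rings close through a chair–chair arrangement of the (E,E)-diene, so anti addition across C5=C10 gives the trans ring fusion (5-H anti to 10-CH3) and the E geometry of C8=C9 places the C11 chain equatorial at C9 (9-H anti to 10-CH3). The absolute configuration comes from the auxiliary, whose cumyl phenyl ring lies over one face of the chelated planar radical so that C5 bonds to the open face; C4 stays epimerisable and is fixed in step 8. The step needs 6-endo over 5-exo closure (secured by the methyl groups on C10 and C8, the alkene carbons nearer the radical, and by the tertiary radicals so formed), a stop after ring B (the chain carries a C13 ketone and no third alkene, and a simple methyl ketone is not oxidised by Mn(III) at this temperature) and exocyclic over endocyclic alkene formation (the usual course of the Cu(II)-mediated elimination, which favours the less substituted alkene). Diastereomers from imperfect facial control should be separable here because the auxiliary is still attached.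

Step 7
Reactants: 13 (1S,2R,5S)-5-methyl-2-(2-phenylpropan-2-yl)cyclohexyl (1S,4aS,5S,8aS)-4a-methyl-6-methylidene-2-oxo-5-(3-oxobutyl)decahydronaphthalene-1-carboxylate
Product: 15 methyl (1S,4aS,5S,8aS)-4a-methyl-6-methylidene-2-oxo-5-(3-oxobutyl)decahydronaphthalene-1-carboxylate, via acylketene 14 (not isolated)
Conditions: MeOH–toluene, DMAP (cat.), sealed tube, 120 °C
Reagents that add atoms: methanol CO
Why: Transesterification of an enolisable β-keto ester: loss of the auxiliary alcohol from the enol gives the acylketene, which excess methanol traps, so the hindered ester is exchanged without hydrolysis and the auxiliary is recovered; C4 remains epimerisable.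

Step 8
Reactants: 15 methyl (1S,4aS,5S,8aS)-4a-methyl-6-methylidene-2-oxo-5-(3-oxobutyl)decahydronaphthalene-1-carboxylate
Product: 16 methyl (1R,4aR,5S,8aR)-1,4a-dimethyl-6-methylidene-2-oxo-5-(3-oxobutyl)decahydronaphthalene-1-carboxylate
Conditions: K2CO3, MeI, acetone, reflux
Reagents that add atoms: iodomethane CI
Why: C-Alkylation of the β-keto ester enolate: the electrophile should approach C4 from the α face, anti to the axial 10-methyl (1,3-diaxial hindrance on the β face), so the new methyl is equatorial (4α) and the ester axial (4β), as is known for methylation of 3-oxo-4-alkoxycarbonyl trans-decalins.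

Step 9
Reactants: 16 methyl (1R,4aR,5S,8aR)-1,4a-dimethyl-6-methylidene-2-oxo-5-(3-oxobutyl)decahydronaphthalene-1-carboxylate, 17 ethyl 2-[di(propan-2-yloxy)phosphoryl]acetate
Product: 18 methyl (1R,4aR,5S,8aR)-5-[(3E)-5-ethoxy-3-methyl-5-oxopent-3-en-1-yl]-1,4a-dimethyl-6-methylidene-2-oxodecahydronaphthalene-1-carboxylate
Conditions: 17, NaH, THF, 0 °C; then 16, 0 °C to rt
Reagents that add atoms: none
Why: Horner–Wadsworth–Emmons olefination should occur at the unhindered C13 methyl ketone and not at the C3 ketone flanked by the quaternary C4, and the bulky diisopropyl phosphonate should favour the 13E enoate (the minor Z isomer is removed by chromatography).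

Step 10
Reactants: 18 methyl (1R,4aR,5S,8aR)-5-[(3E)-5-ethoxy-3-methyl-5-oxopent-3-en-1-yl]-1,4a-dimethyl-6-methylidene-2-oxodecahydronaphthalene-1-carboxylate
Product: 19 C3 tosylhydrazone of 18
Conditions: TsNHNH2, EtOH, AcOH (cat.), reflux
Reagents that add atoms: 4-methylbenzenesulfonohydrazide Cc1ccc(cc1)S(=O)(=O)NN
Why: Tosylhydrazone formation at the only remaining ketone is the first half of a Caglioti-type deoxygenation that tolerates both alkenes and both esters.

Step 11
Reactants: 19 C3 tosylhydrazone of 18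
Product: 21 methyl (1S,4aR,5S,8aR)-5-[(3E)-5-ethoxy-3-methyl-5-oxopent-3-en-1-yl]-1,4a-dimethyl-6-methylidenedecahydronaphthalene-1-carboxylate, via N-boryl tosylhydrazine 20 (not isolated)
Conditions: catecholborane, CHCl3, 0 °C to rt; then NaOAc·3H2O, reflux
Reagents that add atoms: catecholborane B1Oc2ccccc2O1 (its atoms stay only in 20)
Why: Catecholborane variant of the Caglioti reduction: hydride adds to C=N, acetate induces loss of sulfinate and the diazene loses N2, leaving CH2 at C3 without touching the alkenes, the esters or any stereocentre.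

Step 12
Reactants: 21 methyl (1S,4aR,5S,8aR)-5-[(3E)-5-ethoxy-3-methyl-5-oxopent-3-en-1-yl]-1,4a-dimethyl-6-methylidenedecahydronaphthalene-1-carboxylate
Product: 22 methyl (1S,4aR,5S,8aR)-5-[(3E)-5-hydroxy-3-methylpent-3-en-1-yl]-1,4a-dimethyl-6-methylidenedecahydronaphthalene-1-carboxylate
Conditions: DIBAL-H (2.2 equiv), CH2Cl2, −78 °C; aq. Rochelle salt
Reagents that add atoms: none
Why: DIBAL-H 1,2-reduction should convert the unhindered conjugated ethyl ester into the E allylic alcohol, while the axial, neopentyl-type methyl ester at C4 is too hindered to react at this temperature.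

Step 13
Reactants: 22 methyl (1S,4aR,5S,8aR)-5-[(3E)-5-hydroxy-3-methylpent-3-en-1-yl]-1,4a-dimethyl-6-methylidenedecahydronaphthalene-1-carboxylate, 23 hexadecanoyl chloride
Product: 24 methyl (1S,4aR,5S,8aR)-5-[(3E)-5-(hexadecanoyloxy)-3-methylpent-3-en-1-yl]-1,4a-dimethyl-6-methylidenedecahydronaphthalene-1-carboxylate
Conditions: pyridine, DMAP (cat.), CH2Cl2, 0 °C to rt
Reagents that add atoms: none
Why: DMAP-catalysed acylation (nucleophilic acyl substitution) of the primary allylic alcohol gives the palmitate under conditions that leave the exocyclic alkene, the E alkene and the methyl ester unchanged.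

**Compound list**
1 | (5E)-6,10-dimethylundeca-5,9-dien-2-one ((E)-geranylacetone) | CC(=O)CC/C=C(\C)CCC=C(C)C | starting material
2 | 2-[(3E)-4,8-dimethylnona-3,7-dien-1-yl]-2-methyl-1,3-dioxolane | CC1(CC/C=C(\C)CCC=C(C)C)OCCO1 | intermediate
3 | (2E,6E)-2,6-dimethyl-9-(2-methyl-1,3-dioxolan-2-yl)nona-2,6-dien-1-ol | CC1(CC/C=C(\C)CC/C=C(\C)CO)OCCO1 | intermediate
4 | (2E,6E)-2,6-dimethyl-9-(2-methyl-1,3-dioxolan-2-yl)nona-2,6-dien-1-yl methanesulfonate (not isolated) | CC1(CC/C=C(\C)CC/C=C(\C)COS(C)(=O)=O)OCCO1 | intermediate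
5 | 2-[(3E,7E)-9-bromo-4,8-dimethylnona-3,7-dien-1-yl]-2-methyl-1,3-dioxolane | CC1(CC/C=C(\C)CC/C=C(\C)CBr)OCCO1 | intermediate
6 | (+)-8-phenylmenthol, (1S,2R,5S)-5-methyl-2-(2-phenylpropan-2-yl)cyclohexan-1-ol | O[C@H]1C[C@@H](C)CC[C@@H]1C(C)(C)c1ccccc1 | starting material
7 | 2,2,6-trimethyl-4H-1,3-dioxin-4-one | CC1=CC(=O)OC(C)(C)O1 | starting material
8 | acetylketene, 3-oxobut-1-en-1-one (not isolated) | CC(=O)C=C=O | intermediate
9 | (1S,2R,5S)-5-methyl-2-(2-phenylpropan-2-yl)cyclohexyl 3-oxobutanoate | CC(=O)CC(=O)O[C@H]1C[C@@H](C)CC[C@@H]1C(C)(C)c1ccccc1 | intermediate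
10 | sodium lithium 2,4-dianion of 9 (not isolated) | [CH2-]C(=O)[CH-]C(=O)O[C@H]1C[C@@H](C)CC[C@@H]1C(C)(C)c1ccccc1.[Na+].[Li+] | intermediate
11 | (1S,2R,5S)-5-methyl-2-(2-phenylpropan-2-yl)cyclohexyl (6E,10E)-6,10-dimethyl-13-(2-methyl-1,3-dioxolan-2-yl)-3-oxotrideca-6,10-dienoate (not isolated) | CC1(CC/C=C(\C)CC/C=C(\C)CCC(=O)CC(=O)O[C@H]2C[C@@H](C)CC[C@@H]2C(C)(C)c2ccccc2)OCCO1 | intermediate
12 | (1S,2R,5S)-5-methyl-2-(2-phenylpropan-2-yl)cyclohexyl (6E,10E)-6,10-dimethyl-3,14-dioxopentadeca-6,10-dienoate | CC(=O)CC/C=C(\C)CC/C=C(\C)CCC(=O)CC(=O)O[C@H]1C[C@@H](C)CC[C@@H]1C(C)(C)c1ccccc1 | intermediate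
13 | (1S,2R,5S)-5-methyl-2-(2-phenylpropan-2-yl)cyclohexyl (1S,4aS,5S,8aS)-4a-methyl-6-methylidene-2-oxo-5-(3-oxobutyl)decahydronaphthalene-1-carboxylate (trans-decalin; 5α-H, 9α-H, 10β-CH3; C4–H epimerisable, drawn with the equatorial ester) | C=C1CC[C@@H]2[C@](C)(CCC(=O)[C@H]2C(=O)O[C@H]3C[C@@H](C)CC[C@@H]3C(C)(C)c4ccccc4)[C@H]1CCC(C)=O | intermediate
14 | acylketene, (4aR,5S,8aR)-4a-methyl-6-methylidene-1-(oxomethylidene)-5-(3-oxobutyl)octahydronaphthalen-2(1H)-one (not isolated) | C=C1CC[C@@H]2[C@](C)(CCC(=O)C2=C=O)[C@H]1CCC(C)=O | intermediate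
15 | methyl (1S,4aS,5S,8aS)-4a-methyl-6-methylidene-2-oxo-5-(3-oxobutyl)decahydronaphthalene-1-carboxylate (C4–H epimerisable, drawn with the equatorial ester) | C=C1CC[C@@H]2[C@](C)(CCC(=O)[C@H]2C(=O)OC)[C@H]1CCC(C)=O | intermediate
16 | methyl (1R,4aR,5S,8aR)-1,4a-dimethyl-6-methylidene-2-oxo-5-(3-oxobutyl)decahydronaphthalene-1-carboxylate (methyl 3,13-dioxo-14,15-dinorlabd-8(17)-en-19-oate; 4α-CH3, 4β-CO2CH3) | C=C1CC[C@@H]2[C@](C)(CCC(=O)[C@]2(C)C(=O)OC)[C@H]1CCC(C)=O | intermediate
17 | ethyl 2-[di(propan-2-yloxy)phosphoryl]acetate | CCOC(=O)CP(=O)(OC(C)C)OC(C)C | starting material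
18 | methyl (1R,4aR,5S,8aR)-5-[(3E)-5-ethoxy-3-methyl-5-oxopent-3-en-1-yl]-1,4a-dimethyl-6-methylidene-2-oxodecahydronaphthalene-1-carboxylate | C=C1CC[C@@H]2[C@](C)(CCC(=O)[C@]2(C)C(=O)OC)[C@H]1CC/C(C)=C/C(=O)OCC | intermediate
19 | methyl (1R,4aR,5S,8aR)-5-[(3E)-5-ethoxy-3-methyl-5-oxopent-3-en-1-yl]-1,4a-dimethyl-6-methylidene-2-[2-(4-methylbenzenesulfonyl)hydrazinylidene]decahydronaphthalene-1-carboxylate (C=N geometry not defined) | C=C1CC[C@@H]2[C@](C)(CCC(=NNS(=O)(=O)c3ccc(C)cc3)[C@]2(C)C(=O)OC)[C@H]1CC/C(C)=C/C(=O)OCC | intermediate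
20 | N-(1,3,2-benzodioxaborol-2-yl)-N′-tosylhydrazine formed by hydride addition to C3 of 19 (C3 configuration not defined; not isolated) | C=C1CC[C@@H]2[C@](C)(CCC(N(NS(=O)(=O)c3ccc(C)cc3)B3Oc4ccccc4O3)[C@]2(C)C(=O)OC)[C@H]1CC/C(C)=C/C(=O)OCC | intermediate
21 | methyl (1S,4aR,5S,8aR)-5-[(3E)-5-ethoxy-3-methyl-5-oxopent-3-en-1-yl]-1,4a-dimethyl-6-methylidenedecahydronaphthalene-1-carboxylate | C=C1CC[C@@H]2[C@](C)(CCC[C@]2(C)C(=O)OC)[C@H]1CC/C(C)=C/C(=O)OCC | intermediate
22 | methyl (1S,4aR,5S,8aR)-5-[(3E)-5-hydroxy-3-methylpent-3-en-1-yl]-1,4a-dimethyl-6-methylidenedecahydronaphthalene-1-carboxylate (methyl isocupressate) | C=C1CC[C@@H]2[C@](C)(CCC[C@]2(C)C(=O)OC)[C@H]1CC/C(C)=C/CO | intermediate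
23 | hexadecanoyl chloride (palmitoyl chloride) | CCCCCCCCCCCCCCCC(=O)Cl | starting material
24 | methyl (1S,4aR,5S,8aR)-5-[(3E)-5-(hexadecanoyloxy)-3-methylpent-3-en-1-yl]-1,4a-dimethyl-6-methylidenedecahydronaphthalene-1-carboxylate | C=C1CC[C@@H]2[C@](C)(CCC[C@]2(C)C(=O)OC)[C@H]1CC/C(C)=C/COC(=O)CCCCCCCCCCCCCCC | target

**Step count**
Total steps: 13. Longest linear sequence: 12 steps (steps 1–3 and 5–13 from 1; step 4 is a one-step side branch).

**Steps most likely to fail**

Step 6. The cyclised product is still an enolisable C4–H β-keto ester and may be oxidised again by Mn(III), and facial control by the auxiliary may be incomplete. The fallback sets out from 12 and comes back at 13. Chlorination of 12 between the two carbonyl groups (SO2Cl2, CH2Cl2, 0 °C) should give (1S,2R,5S)-5-methyl-2-(2-phenylpropan-2-yl)cyclohexyl (6E,10E)-2-chloro-6,10-dimethyl-3,14-dioxopentadeca-6,10-dienoate F1. The same Mn(OAc)3/Cu(OAc)2 cyclisation should then give the 4-chloro bicycle, (1S,2R,5S)-5-methyl-2-(2-phenylpropan-2-yl)cyclohexyl 1-chloro-4a-methyl-6-methylidene-2-oxo-5-(3-oxobutyl)decahydronaphthalene-1-carboxylate F2. Its quaternary C4 blocks further oxidation, and Zn dust in AcOH then removes the chlorine to return 13.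

Step 7. The auxiliary alcohol may not be expelled at a temperature the exocyclic alkene tolerates, or the acylketene may be lost to side reactions. The fallback sets out from 5 and comes back at 15; it places the chirality in a Lewis acid so that the methyl ester is present from the start.
- Bromide 5 is alkylated with the dianion of methyl acetoacetate (NaH, n-BuLi, THF, 0 °C) to give methyl (6E,10E)-6,10-dimethyl-13-(2-methyl-1,3-dioxolan-2-yl)-3-oxotrideca-6,10-dienoate F3.
- Dilute HCl in the work-up converts this into methyl (6E,10E)-6,10-dimethyl-3,14-dioxopentadeca-6,10-dienoate F4.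
- PhSeCl and pyridine give methyl (6E,10E)-6,10-dimethyl-3,14-dioxo-2-(phenylselanyl)pentadeca-6,10-dienoate F5.
- Irradiation with Mg(ClO4)2 and a C2-symmetric bis(oxazoline) ligand at low temperature (enantioselective PhSe-group-transfer tandem radical cyclisation, ligand enantiomer chosen for the 5α-H,10β-CH3 series) should give methyl 4a-methyl-6-methyl-2-oxo-5-(3-oxobutyl)-6-(phenylselanyl)decahydronaphthalene-1-carboxylate F6.
- H2O2 and pyridine at 0 °C give the selenoxide of F6, methyl 4a-methyl-6-methyl-2-oxo-5-(3-oxobutyl)-6-(phenylseleninyl)decahydronaphthalene-1-carboxylate F7, which should lose PhSeOH by syn-elimination towards the C17 methyl to give 15.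

Step 10. Condensation at the hindered C3 carbonyl next to the quaternary C4 may be slow or incomplete, or the hydrazide may attack the neighbouring ester. The fallback sets out from 18 and comes back at 21 (Barton–McCombie deoxygenation). NaBH4 in MeOH at 0 °C reduces only the C3 ketone to methyl 5-[(3E)-5-ethoxy-3-methyl-5-oxopent-3-en-1-yl]-2-hydroxy-1,4a-dimethyl-6-methylidenedecahydronaphthalene-1-carboxylate F8 (mainly the equatorial alcohol expected). PhOC(S)Cl, pyridine and DMAP give the O-phenyl thionocarbonate, methyl 5-[(3E)-5-ethoxy-3-methyl-5-oxopent-3-en-1-yl]-1,4a-dimethyl-6-methylidene-2-[(phenoxycarbonothioyl)oxy]decahydronaphthalene-1-carboxylate F9. Bu3SnH and AIBN in toluene at 90 °C then give 21.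

Further compounds
F1 | step 6 | (1S,2R,5S)-5-methyl-2-(2-phenylpropan-2-yl)cyclohexyl (6E,10E)-2-chloro-6,10-dimethyl-3,14-dioxopentadeca-6,10-dienoate | CC(=O)CC/C=C(\C)CC/C=C(\C)CCC(=O)C(Cl)C(=O)O[C@H]1C[C@@H](C)CC[C@@H]1C(C)(C)c1ccccc1
F2 | step 6 | (1S,2R,5S)-5-methyl-2-(2-phenylpropan-2-yl)cyclohexyl 1-chloro-4a-methyl-6-methylidene-2-oxo-5-(3-oxobutyl)decahydronaphthalene-1-carboxylate (C4 configuration not defined) | C=C1CC[C@@H]2[C@](C)(CCC(=O)C2(Cl)C(=O)O[C@H]3C[C@@H](C)CC[C@@H]3C(C)(C)c4ccccc4)[C@H]1CCC(C)=O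
F3 | step 7 | methyl (6E,10E)-6,10-dimethyl-13-(2-methyl-1,3-dioxolan-2-yl)-3-oxotrideca-6,10-dienoate | CC1(CC/C=C(\C)CC/C=C(\C)CCC(=O)CC(=O)OC)OCCO1
F4 | step 7 | methyl (6E,10E)-6,10-dimethyl-3,14-dioxopentadeca-6,10-dienoate | CC(=O)CC/C=C(\C)CC/C=C(\C)CCC(=O)CC(=O)OC
F5 | step 7 | methyl (6E,10E)-6,10-dimethyl-3,14-dioxo-2-(phenylselanyl)pentadeca-6,10-dienoate | CC(=O)CC/C=C(\C)CC/C=C(\C)CCC(=O)C([Se]c1ccccc1)C(=O)OC
F6 | step 7 | methyl 4a-methyl-6-methyl-2-oxo-5-(3-oxobutyl)-6-(phenylselanyl)decahydronaphthalene-1-carboxylate (C8 configuration not defined) | CC1([Se]c2ccccc2)CC[C@@H]2[C@](C)(CCC(=O)[C@H]2C(=O)OC)[C@H]1CCC(C)=O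
F7 | step 7 | methyl 4a-methyl-6-methyl-2-oxo-5-(3-oxobutyl)-6-(phenylseleninyl)decahydronaphthalene-1-carboxylate | CC1([Se](=O)c2ccccc2)CC[C@@H]2[C@](C)(CCC(=O)[C@H]2C(=O)OC)[C@H]1CCC(C)=O
F8 | step 10 | methyl 5-[(3E)-5-ethoxy-3-methyl-5-oxopent-3-en-1-yl]-2-hydroxy-1,4a-dimethyl-6-methylidenedecahydronaphthalene-1-carboxylate (C3 configuration not defined) | C=C1CC[C@@H]2[C@](C)(CCC(O)[C@]2(C)C(=O)OC)[C@H]1CC/C(C)=C/C(=O)OCC
F9 | step 10 | methyl 5-[(3E)-5-ethoxy-3-methyl-5-oxopent-3-en-1-yl]-1,4a-dimethyl-6-methylidene-2-[(phenoxycarbonothioyl)oxy]decahydronaphthalene-1-carboxylate | C=C1CC[C@@H]2[C@](C)(CCC(OC(=S)Oc3ccccc3)[C@]2(C)C(=O)OC)[C@H]1CC/C(C)=C/C(=O)OCC
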